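- The isomer of the product and the target, I supposed, grew from different parents: the isomer from the other conformer, the target from the starting material.

| flask | starting material | other conformer | protic impurity | remark | time |
|---|---|---|---|---|---|
| zeta | 20 mM | 3.4 mM | 2 mM | run made earlier |  |
| alpha | 20 mM | 7.5 mM | 2 mM | run made earlier |  |
| flask | 20 mM | 5.00 mM | 2.00 mM |  | 2.0 h |

| run | time / min | isomer of the product / % | target / % |
|---|---|---|---|
| zeta | 6.00 | 60.4 | 21.6 |
| zeta | 8.00 | 64.3 | 23.8 |
| zeta | 12.0 | 65.6 | 25.1 |
| zeta | 20.0 | 64.5 | 26.7 |
| zeta | 30.0 | 63.4 | 28.6 |
| zeta | 50.0 | 60.4 | 32.2 |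
| zeta | 80.0 | 56.6 | 36.1 |
| alpha | 6.00 | 61.9 | 21.2 |
| alpha | 8.00 | 65.6 | 22.5 |
| alpha | 12.0 | 67.0 | 24.1 |
| alpha | 20.0 | 65.8 | 25.7 |
| alpha | 30.0 | 65.0 | 27.9 |
| alpha | 50.0 | 61.7 | 31.2 |
| alpha | 80.0 | 57.1 | 35.7 |

(standard deviation of a reading: 0.3 percentage points)



- share of isomer of the product in isomer of the product plus target at 3.0 s
- share of isomer of the product in isomer of the product plus target at 2.0 h

- So I divided one rate by the other and time dropped out: the ratio of their rates follows [other conformer]/[starting material], and 3.0 s lies far before the first reading at 6.00 min.
- For my upper bound I took that first reading, where isomer over target averaged 2.86 across both runs; I read this as a conformer pair already mixed, which gave a share of about 74.1%.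
- For my lower bound I supposed the conformers stand equal at balance, a supposition of mine and not a reading.
- The start selectivity factor, that mixed ratio times the charged [other conformer]/[starting material], was then 0.715 for this flask, a share of 41.7%. My hand went no further, and I leaned towards this floor.
- The forecast said 75.3% and 56.4%, warning that “initial selectivity could differ”; its early figure stood just above my ceiling.
- The flask gave 46.3% and 55.9%, so the early share lay 4.6 percentage points above my floor, and the forecast's late share held within its tolerance.

    target ⇌ isomer of the product (K = 0.470, k = 0.00160 min⁻¹)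
    other conformer + protic impurity → quenched substrate (k = 55.0 L mol⁻¹ min⁻¹)
    other conformer → isomer of the product (k = 0.540 min⁻¹)
    starting material ⇌ other conformer (K = 1.30, k = 2.30 min⁻¹)
    starting material ⇌ dormant form (K = 0.910, k = 0.0160 min⁻¹)
    starting material → target (k = 0.190 min⁻¹)

- The neighbouring flask, charged with 80 mM of starting material, had a start selectivity factor of 0.179, a floor of 15.2%. It gave 25.2% at 3.0 s, above that floor and below the ceiling, and 55.5% at 2.0 h.

The runs were generated by integration from invented constants, and the scatter is random.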